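All runs stem from a simulated flask on assumed constants, and the scatter is random.

If this flask was to be repeated, the thing to watch was the turnovers of the catalyst, so I left this note at the bench.

| setting | elm | oak | birch | grey | blue | teal |
|---|---|---|---|---|---|---|
| substrate | 0.10 M | 0.050 M | 0.075 M | 0.10 M (fed, over 30.0 min) | 0.10 M | 0.10 M |
| catalyst | 2.9 mol% | 2.9 mol% | 2.9 mol% | 2.9 mol% | 2.9 mol% | 2.9 mol% |
| remark | run made earlier | run made earlier | run made earlier | a stirred flask in which substrate is dosed at a steady rate over 30.0 min without added volume, worked up at 30 min | one stirred flow tank at steady state, fed with the mixture as stated, mean residence time 30 min | everything together in a closed stirred flask, run for 30 min |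
| time |  |  |  | 30 min |  | 30 min |

- elm (time / min: target / %, side product A / %, isomer of the product / %): 2.50: 3, 0, 0; 4.00: 5, 2, 0; 6.00: 8, 3, 1; 8.00: 10, 5, 1; 12.0: 11, 6, 0; 20.0: 20, 5, 6; 30.0: 18, 11, 7
- oak (time / min: target / %, side product A / %, isomer of the product / %): 1.33: 0, 4, 0; 4.00: 3, 3, 3; 6.00: 7, 0, 0; 10.0: 6, 3, 2; 15.0: 8, 9, 3; 20.0: 13, 10, 2; 25.0: 12, 10, 4
- birch (time / min: target / %, side product A / %, isomer of the product / %): 1.33: 1, 3, 0; 4.00: 3, 2, 0; 6.00: 7, 2, 1; 10.0: 13, 10, 1; 15.0: 12, 6, 1; 20.0: 15, 9, 0; 25.0: 14, 9, 6

(readings scatter by 2 percentage points)

- a species is counted by the substrate in it: one side product B counts as two
- the stated concentrations are those of everything mixed, before any reaction; amounts are the same in each set-up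
- the feed brings no volume worth counting
- the earlier runs were made in a closed, stirred flask

- order of the set-ups by the share of target in all that became target or side product A or isomer of the product or side product B, at the outlet or at the end, highest first (grey / blue / teal)
- share of target in all that became target or side product A or isomer of the product or side product B, at the outlet or at the end, grey
- share of target in all that became target or side product A or isomer of the product or side product B, at the outlet or at the end, blue
- share of target in all that became target or side product A or isomer of the product or side product B, at the outlet or at the end, teal

I counted target plus isomer of the product, which appeared late and which I took as target's descendant, and divided by the catalyst loading, the time and c(substrate) as charged. The elm run at 8.00 min gave 4.74 /M/min. I called this the turnover constant, the turnover frequency of the catalyst per unit of c(substrate). The oak run at 10.0 min gave 5.52 /M/min, and with a scatter of 2 percentage points on each reading I held the two as one constant.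

For teal, which has elm's charge, this meant a half-life of substrate on the catalyst of 50.4 min, taking that route by itself, which is longer than the run. So 33.8% of the charge was due through the catalyst by the end, yet elm showed 25.0% as target and isomer at 30.0 min. I marked that gap of 8.8 points, a warning within reach of the scatter, as the point to watch, since side product B went unread.

The forecast, saying of grey “its young target has barely isomerised”, gave grey > teal > blue, with 55% for grey, 41% for blue and 51% for teal.

The flasks gave grey > teal > blue, with 41.8% in grey, 27.8% in blue and 31.0% in teal.

    substrate + target → side product B (k = 0.440 /M/min)
    substrate + catalyst → catalyst + target (k = 5.50 /M/min)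
    substrate → side product A (k = 0.00580 /min)
    target + catalyst ⇌ isomer of the product + catalyst, rate k4*[catalyst]*[target] forward; the back reaction follows from the equilibrium constant (K = 0.740, k = 9.10 /M/min)

In teal, with the other concentrations as charged, target had a half-life of 16 min by passing with substrate into side product B, shorter than its 26 min by the forward step to the isomer and than the 43 min of substrate on the catalyst. In blue, where c(substrate) stood at 0.0550 M, my turnover constant, a reading from elm that carries its scatter, put the estimate at 7.82 turnovers in a mean residence time of 30 min, or roughly 22.7% of the charge, while 45.0% of the substrate was gone from the tank.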